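**Plan**
- Retrosynthetic cuts, in order: the C7–O ester bond (linoleoyl chloride); the C5–C6 bond (vinylogous Dieckmann closure of the carbocycle); then both bonds from C8a to C1 and C4a, which takes one carbon out of the pyran and leaves (2R)-2,4-dimethyl-2,3-dihydrofuran plus a bromo(diazo)ketone.
- Forward order: the five-membered cyclic enol ether is made from (R)-γ-valerolactone and the acyl carbene precursor from (R)-lactic acid. Rhodium carbene transfer then inserts C8a into the C1=C4a bond, so the oxolane ring becomes the pyran ring and the two halves are joined. The carbocycle closes next and the fatty ester is attached last.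
- Enabling feature: in the target the ring oxygen O2 is followed by three contiguous sp2 carbons, C1=C8a–C4a(=C5), with the C8 carbonyl on the middle one. This O2–C1–C8a–C4a array is the allyl cation (less the proton at C5) that a 6-acyl-6-bromo-2-oxabicyclo[3.1.0]hexane releases when its ring-fusion bond opens.
- Stereochemistry: C3 comes from (R)-γ-valerolactone and is never touched. C7 comes from (R)-lactic acid by self-regeneration of the stereocentre through its cis pivalaldehyde acetal. Both Z alkenes come from linoleoyl chloride.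

Key step: step 8

Remark: the target is numbered as an isochromene (C1, O2, C3, C4, C4a, C5 to C8, C8a); stereocentres that are destroyed later (lactone α-carbon, lactol and acetal carbons, the carbinol of 9) are carried as mixtures.

Step 1
Reactants: 1 (R)-γ-valerolactone
Product: 2 (3RS,5R)-3,5-dimethyloxolan-2-one
Conditions: LDA, THF, −78 °C; MeI, −78 → −20 °C
Reagents that add atoms: methyl iodide, CI
Why: Kinetic lithium enolate alkylation of a γ-lactone with methyl iodide is standard; the new α-centre (expected mainly trans to the ring methyl) is destroyed in step 3, so its configuration does not matter.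

Step 2
Reactants: 2 (3RS,5R)-3,5-dimethyloxolan-2-one
Product: 3 (3RS,5R)-3,5-dimethyloxolan-2-ol
Conditions: DIBAL-H, CH2Cl2, −78 °C; aq. Rochelle salt
Reagents that add atoms: none
Why: At −78 °C the partial lactone reduction should stop at the aluminium hemiacetal, which gives the lactol on work-up.

Step 3
Reactants: 3 (3RS,5R)-3,5-dimethyloxolan-2-ol
Product: 4 (2R)-2,4-dimethyl-2,3-dihydrofuran
Conditions: MsCl, Et3N, CH2Cl2, −20 °C → reflux; distillation
Reagents that add atoms: none
Why: The anomeric mesylate (or chloride) formed in situ should ionise and lose its only β-hydrogen to triethylamine, the usual lactol-to-glycal dehydration, giving the endocyclic enol ether without touching the methyl-bearing carbinol stereocentre.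

Step 4
Reactants: 5 (R)-lactic acid; 6 pivalaldehyde
Product: 7 (2R,5R)-2-tert-butyl-5-methyl-1,3-dioxolan-4-one
Conditions: TsOH (cat.), H2SO4 (cat.), pentane, reflux, Dean–Stark; recrystallisation of the cis isomer
Reagents that add atoms: none
Why: Acid-catalysed acetalisation of the α-hydroxy acid with water removal should give the dioxolanone, whose cis isomer (tert-butyl and methyl on the same face) is the favoured, crystalline one; the lactic acid centre is not touched.

Step 5
Reactants: 7 (2R,5R)-2-tert-butyl-5-methyl-1,3-dioxolan-4-one; 8 acetaldehyde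
Product: 9 (2R,5S)-2-tert-butyl-5-[(1RS)-1-hydroxyethyl]-5-methyl-1,3-dioxolan-4-one
Conditions: LDA, THF, −78 °C; 8, −78 °C; aq. NH4Cl
Reagents that add atoms: none
Why: Aldol addition of the dioxolanone lithium enolate should occur on the face opposite the tert-butyl group (self-regeneration of the stereocentre), so the new C–C bond replaces the former C–H with retention and fixes the quaternary centre that becomes C7; the carbinol centre is removed in step 6.

Step 6
Reactants: 9 (2R,5S)-2-tert-butyl-5-[(1RS)-1-hydroxyethyl]-5-methyl-1,3-dioxolan-4-one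
Product: 10 (2R,5S)-5-acetyl-2-tert-butyl-5-methyl-1,3-dioxolan-4-one
Conditions: Dess–Martin periodinane, NaHCO3, CH2Cl2, rt
Reagents that add atoms: none
Why: Dess–Martin oxidation of the secondary alcohol should give the methyl ketone under neutral conditions that leave the acyl acetal and the non-enolisable quaternary centre intact.

Step 7
Reactants: 10 (2R,5S)-5-acetyl-2-tert-butyl-5-methyl-1,3-dioxolan-4-one
Product: 12 (2R,5S)-2-tert-butyl-5-(diazoacetyl)-5-methyl-1,3-dioxolan-4-one, via trifluoroacetylated diketone 11 (not isolated)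
Conditions: LiHMDS, THF, −78 °C; CF3CO2CH2CF3; then MsN3, Et3N, H2O, MeCN, rt
Reagents that add atoms: methanesulfonyl azide, CS(=O)(=O)N=[N+]=[N-]; 2,2,2-trifluoroethyl trifluoroacetate, O=C(OCC(F)(F)F)C(F)(F)F (trifluoroacetyl group of 11 only)
Why: Deacylative (Regitz-type) diazo transfer: the only enolisable position, the acetyl methyl, is trifluoroacetylated through its lithium enolate, and the activated 1,3-diketone 11 should take the diazo group from mesyl azide with loss of the trifluoroacetyl group.

Step 8
Reactants: 12 (2R,5S)-2-tert-butyl-5-(diazoacetyl)-5-methyl-1,3-dioxolan-4-one; 4 (2R)-2,4-dimethyl-2,3-dihydrofuran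
Product: 16 (2R,5S)-2-tert-butyl-5-{[(6R)-2-methoxy-4,6-dimethyl-5,6-dihydro-2H-pyran-3-yl]carbonyl}-5-methyl-1,3-dioxolan-4-one (anomeric mixture at the acetal carbon), via bromodiazoketone 13 (not isolated), via bromocyclopropane 14 (not isolated), via 2-bromo-2H-pyran 15 (not isolated)
Conditions: NBS, DBU, CH2Cl2, −78 → 0 °C, cold SiO2 plug; then 4 (2 equiv), Rh2(esp)2 (1 mol %; esp = α,α,α′,α′-tetramethyl-1,3-benzenedipropanoate), CH2Cl2, −20 → 0 °C; then MeOH, 2,6-lutidine, −40 °C → rt
Reagents that add atoms: N-bromosuccinimide, O=C1CCC(=O)N1Br (bromine of 13 to 15 only); methanol, CO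
Why: Proposed new method: the bromo(acyl) rhodium carbene from 13 should be attacked by the nucleophilic β-carbon of the cyclic enol ether 4 and close by [2+1] carbene transfer to the donor–acceptor bromocyclopropane 14; its bromide syn to the oxolane ring then leaves with disrotatory two-electron electrocyclic opening of the shared C1–C4a bond (cyclopropyl to allyl cation, pushed by the ring oxygen), so that C8a is inserted and the five-membered oxolane becomes the six-membered pyran as oxocarbenium bromide 15, which methanol captures at C1. The closest known reaction types are the Ciamician–Dennstedt-type ring expansion of cyclic enol ethers (glycals, dihydrofurans) through dihalocarbene adducts and the Rh2(esp)2-catalysed one-carbon insertion of halodiazoacetates into indoles; NBS/DBU bromination of a diazomethyl carbon is known for diazoacetates, diazophosphonates and diazoamides. Ring modes: the three-membered ring forms by cheletropic [2+1] addition, and the pyran is not closed by a new ring bond but arises by electrocyclic cleavage of the ring-fusion bond (one-atom ring expansion). No stereocentre of the target is created: C3 is untouched, the acetal carbon C1 of 16 forms as an anomeric mixture that is erased in step 9, and the future C7 is quaternary and cannot epimerise. The step needs intermolecular cyclopropanation in preference to carbonyl-ylide formation with the lactone carbonyl; the high nucleophilicity and excess of 4 favour this, and the halodiazoketone is made separately so that NBS never meets the enol ether. It also needs the bromide on the face syn to the oxolane ring (the bulky acyl group should prefer the exo position, and the donor–acceptor cyclopropane can epimerise by reversible C1–C8a heterolysis) and capture at C1 instead of proton loss towards C4, which the oxygen-stabilised charge at C1 and the cold methanol/2,6-lutidine quench should secure.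

Step 9
Reactants: 16 (2R,5S)-2-tert-butyl-5-{[(6R)-2-methoxy-4,6-dimethyl-5,6-dihydro-2H-pyran-3-yl]carbonyl}-5-methyl-1,3-dioxolan-4-one
Product: 18 (3R,7R)-7-hydroxy-3,7-dimethyl-3,4-dihydro-6H-isochromene-6,8(7H)-dione, via methoxy enedione 17 (not isolated)
Conditions: LDA (3 equiv), THF, −78 → 0 °C; AcOH
Reagents that add atoms: none
Why: LDA should remove a proton from the methyl group syn to the ketone (γ-deprotonation through a lithium-chelated transition state), the cross-conjugated dienolate should attack the activated acyl-acetal carbonyl in a six-membered vinylogous Dieckmann (Claisen) condensation that expels pivalaldehyde and unveils the C7 alkoxide with the configuration fixed in step 5, and the doubly activated C5 methylene of 17 should then eliminate methoxide from C1 (vinylogous E1cB) to give the push–pull dienone.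

Step 10
Reactants: 18 (3R,7R)-7-hydroxy-3,7-dimethyl-3,4-dihydro-6H-isochromene-6,8(7H)-dione; 19 linoleoyl chloride
Product: 20 (3R,7R)-3,7-dimethyl-6,8-dioxo-3,4,7,8-tetrahydro-6H-isochromen-7-yl (9Z,12Z)-octadeca-9,12-dienoate (CNP0260084.1)
Conditions: pyridine, DMAP, CH2Cl2, 0 °C → rt
Reagents that add atoms: none
Why: DMAP-catalysed acylation with the acid chloride (acylpyridinium intermediate) is the usual way to esterify a hindered tertiary carbinol flanked by carbonyl groups and should leave both stereocentres and the skipped Z,Z-diene untouched.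

**Compound list**
1 | (R)-γ-valerolactone, (5R)-5-methyloxolan-2-one | O=C1CC[C@@H](C)O1 | starting material
2 | (3RS,5R)-3,5-dimethyloxolan-2-one | O=C1C(C)C[C@@H](C)O1 | intermediate
3 | (3RS,5R)-3,5-dimethyloxolan-2-ol (lactol, anomeric mixture) | OC1O[C@H](C)CC1C | intermediate
4 | (2R)-2,4-dimethyl-2,3-dihydrofuran | CC1=CO[C@H](C)C1 | intermediate
5 | (R)-lactic acid | C[C@@H](O)C(=O)O | starting material
6 | pivalaldehyde | CC(C)(C)C=O | starting material
7 | (2R,5R)-2-tert-butyl-5-methyl-1,3-dioxolan-4-one (cis) | C[C@H]1O[C@@H](C(C)(C)C)OC1=O | intermediate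
8 | acetaldehyde | CC=O | starting material
9 | (2R,5S)-2-tert-butyl-5-[(1RS)-1-hydroxyethyl]-5-methyl-1,3-dioxolan-4-one | C[C@@]1(C(C)O)O[C@@H](C(C)(C)C)OC1=O | intermediate
10 | (2R,5S)-5-acetyl-2-tert-butyl-5-methyl-1,3-dioxolan-4-one | C[C@@]1(C(C)=O)O[C@@H](C(C)(C)C)OC1=O | intermediate
11 | (2R,5S)-2-tert-butyl-5-methyl-5-(4,4,4-trifluoro-3-oxobutanoyl)-1,3-dioxolan-4-one | C[C@@]1(C(=O)CC(=O)C(F)(F)F)O[C@@H](C(C)(C)C)OC1=O | intermediate (not isolated)
12 | (2R,5S)-2-tert-butyl-5-(diazoacetyl)-5-methyl-1,3-dioxolan-4-one | C[C@@]1(C(=O)C=[N+]=[N-])O[C@@H](C(C)(C)C)OC1=O | intermediate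
13 | (2R,5S)-5-[bromo(diazo)acetyl]-2-tert-butyl-5-methyl-1,3-dioxolan-4-one | C[C@@]1(C(=O)C(Br)=[N+]=[N-])O[C@@H](C(C)(C)C)OC1=O | intermediate (not isolated)
14 | (2R,5S)-5-{[(3R)-6-bromo-3,5-dimethyl-2-oxabicyclo[3.1.0]hexan-6-yl]carbonyl}-2-tert-butyl-5-methyl-1,3-dioxolan-4-one | C[C@@H]1CC2(C)C(O1)C2(Br)C(=O)[C@]1(C)O[C@@H](C(C)(C)C)OC1=O | intermediate (not isolated)
15 | (2R,5S)-5-{[(6R)-2-bromo-4,6-dimethyl-5,6-dihydro-2H-pyran-3-yl]carbonyl}-2-tert-butyl-5-methyl-1,3-dioxolan-4-one (covalent form of the oxocarbenium bromide) | BrC1O[C@H](C)CC(C)=C1C(=O)[C@]2(C)O[C@@H](C(C)(C)C)OC2=O | intermediate (not isolated)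
16 | (2R,5S)-2-tert-butyl-5-{[(6R)-2-methoxy-4,6-dimethyl-5,6-dihydro-2H-pyran-3-yl]carbonyl}-5-methyl-1,3-dioxolan-4-one | COC1O[C@H](C)CC(C)=C1C(=O)[C@]2(C)O[C@@H](C(C)(C)C)OC2=O | intermediate
17 | (3R,7R)-7-hydroxy-1-methoxy-3,7-dimethyl-3,4-dihydro-1H-isochromene-6,8(5H,7H)-dione (as lithium alkoxide) | O[C@]1(C)C(=O)CC2=C(C(OC)O[C@H](C)C2)C1=O | intermediate (not isolated)
18 | (3R,7R)-7-hydroxy-3,7-dimethyl-3,4-dihydro-6H-isochromene-6,8(7H)-dione | O[C@]1(C)C(=O)C=C2C[C@@H](C)OC=C2C1=O | intermediate
19 | linoleoyl chloride, (9Z,12Z)-octadeca-9,12-dienoyl chloride | CCCCC/C=C\C/C=C\CCCCCCCC(=O)Cl | starting material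
20 | (3R,7R)-3,7-dimethyl-6,8-dioxo-3,4,7,8-tetrahydro-6H-isochromen-7-yl (9Z,12Z)-octadeca-9,12-dienoate | CCCCC/C=C\C/C=C\CCCCCCCC(=O)O[C@]1(C)C(=O)C=C2C[C@@H](C)OC=C2C1=O | target

**Step count and risks**
Total steps: 10. Longest linear sequence: 7 steps (steps 4 to 10, from (R)-lactic acid); steps 1 to 3 form the second branch, joined in step 8.

Most likely to fail:

1. Step 8 (proposed new method). The bromo(acyl) carbene may be diverted into carbonyl-ylide formation with the lactone carbonyl or into formal [3+2] closure through the ketone oxygen instead of cyclopropanation. The bromodiazoketone may decompose before transfer. The allyl cation may also lose a proton towards C4, giving a 2H-pyran whose electrocyclic opening would erode the C3 configuration. The fallback sets out from 4 and 7 and rejoins the route at 16, and keeps the one-carbon ring expansion in its classical form. Dihydrofuran 4 would be treated with bromoform and KOtBu (pentane, −20 °C) to give the dibromocarbene adduct (3R)-6,6-dibromo-3,5-dimethyl-2-oxabicyclo[3.1.0]hexane F1. Warming F1 with K2CO3 in methanol should bring about the well-known gem-dibromocyclopropane ring expansion to (6R)-3-bromo-2-methoxy-4,6-dimethyl-5,6-dihydro-2H-pyran F2. The lithium enolate of 7 would be formylated with ethyl formate to (2R,5S)-2-tert-butyl-5-methyl-4-oxo-1,3-dioxolane-5-carbaldehyde F3. Bromine–lithium exchange of F2 (t-BuLi, THF, −78 °C) and addition to F3 would give the allylic alcohol (2R,5S)-2-tert-butyl-5-{hydroxy[(6R)-2-methoxy-4,6-dimethyl-5,6-dihydro-2H-pyran-3-yl]methyl}-5-methyl-1,3-dioxolan-4-one F4, and Dess–Martin oxidation of F4 would give 16.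

2. Step 9. The dienolate may eliminate methoxide before the C–C bond forms, deprotonation may occur at the ring CH2 instead of the methyl group, or the unprotected C7 alkoxide may fragment by retro-Claisen or α-ketol shift. The fallback sets out from 16 and rejoins at 18, unmasking the acyl donor first and keeping C7–O protected during ring closure. Methanolysis of the acyl acetal (K2CO3, MeOH, 0 °C) would release pivalaldehyde and give methyl (2S)-2-hydroxy-3-[(6R)-2-methoxy-4,6-dimethyl-5,6-dihydro-2H-pyran-3-yl]-2-methyl-3-oxopropanoate F5. Silylation (TESOTf, 2,6-lutidine) would give methyl (2S)-3-[(6R)-2-methoxy-4,6-dimethyl-5,6-dihydro-2H-pyran-3-yl]-2-methyl-3-oxo-2-[(triethylsilyl)oxy]propanoate F6. Dieckmann condensation under equilibrating alkoxide conditions (KOtBu, t-BuOH/THF), with loss of methanol from C1, should give (3R,7R)-3,7-dimethyl-7-[(triethylsilyl)oxy]-3,4-dihydro-6H-isochromene-6,8(7H)-dione F7, and HF·pyridine would release 18.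

3. Step 7. The ketone enolate may attack the acyl-acetal carbonyl of a second molecule (Claisen-type self-condensation), and the dioxolanone may be opened hydrolytically during the aqueous amine stage of the diazo transfer. The fallback sets out from 7 and rejoins at 12 by acylation of diazomethane instead of diazo transfer. Carboxylation of the lithium enolate of 7 with CO2 would give (2R,5S)-2-tert-butyl-5-methyl-4-oxo-1,3-dioxolane-5-carboxylic acid F8. Oxalyl chloride with catalytic DMF would give (2R,5R)-2-tert-butyl-5-methyl-4-oxo-1,3-dioxolane-5-carbonyl chloride F9, and excess diazomethane (Et2O, 0 °C) would give 12.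

Further compounds
F1 | step 8 | (3R)-6,6-dibromo-3,5-dimethyl-2-oxabicyclo[3.1.0]hexane | C[C@@H]1CC2(C)C(O1)C2(Br)Br
F2 | step 8 | (6R)-3-bromo-2-methoxy-4,6-dimethyl-5,6-dihydro-2H-pyran | COC1O[C@H](C)CC(C)=C1Br
F3 | step 8 | (2R,5S)-2-tert-butyl-5-methyl-4-oxo-1,3-dioxolane-5-carbaldehyde | C[C@@]1(C=O)O[C@@H](C(C)(C)C)OC1=O
F4 | step 8 | (2R,5S)-2-tert-butyl-5-{hydroxy[(6R)-2-methoxy-4,6-dimethyl-5,6-dihydro-2H-pyran-3-yl]methyl}-5-methyl-1,3-dioxolan-4-one | COC1O[C@H](C)CC(C)=C1C(O)[C@]2(C)O[C@@H](C(C)(C)C)OC2=O
F5 | step 9 | methyl (2S)-2-hydroxy-3-[(6R)-2-methoxy-4,6-dimethyl-5,6-dihydro-2H-pyran-3-yl]-2-methyl-3-oxopropanoate | COC1O[C@H](C)CC(C)=C1C(=O)[C@](C)(O)C(=O)OC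
F6 | step 9 | methyl (2S)-3-[(6R)-2-methoxy-4,6-dimethyl-5,6-dihydro-2H-pyran-3-yl]-2-methyl-3-oxo-2-[(triethylsilyl)oxy]propanoate | COC1O[C@H](C)CC(C)=C1C(=O)[C@](C)(O[Si](CC)(CC)CC)C(=O)OC
F7 | step 9 | (3R,7R)-3,7-dimethyl-7-[(triethylsilyl)oxy]-3,4-dihydro-6H-isochromene-6,8(7H)-dione | CC[Si](CC)(CC)O[C@]1(C)C(=O)C=C2C[C@@H](C)OC=C2C1=O
F8 | step 7 | (2R,5S)-2-tert-butyl-5-methyl-4-oxo-1,3-dioxolane-5-carboxylic acid | C[C@@]1(C(=O)O)O[C@@H](C(C)(C)C)OC1=O
F9 | step 7 | (2R,5R)-2-tert-butyl-5-methyl-4-oxo-1,3-dioxolane-5-carbonyl chloride | C[C@@]1(C(=O)Cl)O[C@@H](C(C)(C)C)OC1=O
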